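If each product molecule takes one partner, the partner, charged at less than the two substrates together, is the limiting reagent and the yield has a ceiling set by two amounts. The partner ceiling is 30.0% in the north-west flask: partner charged over the two substrates charged together.

| setting | north-west | north | flask |
|---|---|---|---|
| left-handed substrate | 0.047 M | 0.094 M | 0.047 M |
| right-handed substrate | 0.047 M | 0.094 M | 0.047 M |
| partner | 0.0282 M | 0.0282 M | 0.0282 M |
| free catalyst | 0.21 mM | 0.21 mM | 0.21 mM |
| added ligand | 0.57 mM | 0.57 mM | 0.57 mM |
| remark | the very flask that is asked about, followed so far | run made earlier |  |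
| time |  |  | 3.0 d |

| run | time / h | left-handed product / % | right-handed product / % | left-handed substrate / % |
|---|---|---|---|---|
| north-west | 3.00 | 4.3 | 18.9 | 44.2 |
| north-west | 6.00 | 5.7 | 23.0 | 40.5 |
| north-west | 10.0 | 6.0 | 22.9 | 37.3 |
| north-west | 12.0 | 4.4 | 24.1 | 37.8 |
| north-west | 15.0 | 5.5 | 23.6 | 36.3 |
| north-west | 20.0 | 4.6 | 23.7 | 36.5 |
| north | 2.50 | 2.0 | 8.7 | 46.2 |
| north | 8.00 | 1.6 | 12.5 | 44.4 |
| north | 15.0 | 2.9 | 12.0 | 43.2 |
| north | 20.0 | 2.8 | 12.0 | 43.3 |
| north | 30.0 | 2.3 | 11.7 | 42.0 |
| north | 40.0 | 2.3 | 12.7 | 42.7 |
| north | 48.0 | 3.1 | 11.9 | 42.5 |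

(scatter of a reading: 0.5 percentage points)

- excess of left-handed product over right-handed product in the product at 4.0 h
- excess of left-handed product over right-handed product in the product at 3.0 d
- part of the left-handed substrate and right-handed substrate charged together that has reacted at 3.0 d

- free catalyst is single-handed; left-handed substrate and right-handed substrate are mirror images of each other, charged as a racemate, each of them at the stated concentration
- an excess is below zero if the other one leads

The north run holds twice the substrates and the same partner. Its ceiling is 15.0%, and its last total of product reads 15.0%. So the last reading of the north run stands at the ceiling reckoned from its charges.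

In the north-west run the product total reads flat within the scatter from 6.00 h on, at a mean of 28.7%, a little below the ceiling. That plateau is 95.7% of the ceiling. The asked 3.0 d is 12.0 times 6.00 h, so my reckoning takes the plateau as the part reacted.

The excess needs one reading more. It is −62.9% at 3.00 h and −63.5% over the plateau, so I hold that value for both asked times.

The forecast gives −63%, −63% and 29%, reasoning “so the partner runs out”.

The north-west flask gives −62.9%, −63.3% and 29.1%.

    partner + catalyst intermediate B → free catalyst + right-handed product (k = 2580 L mol⁻¹ h⁻¹)
    partner + catalyst intermediate A → free catalyst + left-handed product (k = 6000 L mol⁻¹ h⁻¹)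
    free catalyst + added ligand ⇌ idle complex (K = 8180 L mol⁻¹, k = 194 L mol⁻¹ h⁻¹)
    free catalyst + left-handed substrate ⇌ catalyst intermediate A (K = 33.6 L mol⁻¹, k = 1660 L mol⁻¹ h⁻¹)
    partner → decomposed reagent (k = 0.0194 h⁻¹)
    left-handed substrate ⇌ right-handed substrate (k = 0.0840 h⁻¹)
    free catalyst + right-handed substrate ⇌ catalyst intermediate B (K = 540 L mol⁻¹, k = 7470 L mol⁻¹ h⁻¹)

At 3.00 d the north-west flask holds 0% of its partner and 71% of its left-handed substrate. A neighbour flask charged with 0.048 M of partner has a ceiling of 51.1%, and 95.7% of that is 48.9%. That neighbour flask stands at 49.2% reacted at 3.00 d.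

The readings were computed from invented constants, and the scatter is random.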